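## Analysis of the target

The target 16 is a 2,3-dihydro-1-benzofuran (O1, C2, C3, C3a, C4–C7, C7a) with a 3,4,5-trimethoxyphenyl group on C2, a methyl group on C3, an allyl group on C5 and a free hydroxyl on C6. The SMILES reads as 2S,3S, which puts the C2 aryl group and the C3 methyl group on opposite faces of the five-membered ring (trans); these two adjacent carbons are the only stereocentres. C2 is a benzylic ether carbon between O1 and an electron-rich arene and can epimerise under acid by C2–O1 ionisation, whereas C3 is fixed once made, so the absolute configuration at C3 is the real stereochemical problem. The benzo ring is a resorcinol: O1 (on C7a) and the C6 hydroxyl are meta to each other, and C3 is bound to C3a, ortho to O1 and para to the C6 oxygen. The unit O1–C7a–C3a–C3(H)CH3 is therefore a latent ortho-quinone methide stabilised by the C6 oxygen, and C2 is a single benzylidene carbon that must bond to both of its ends, C3 and O1; this is the feature the route exploits. The allyl group on C5 is ortho to the C6 hydroxyl, the retron of an aromatic Claisen rearrangement, but C7 is ortho to the same oxygen, so regiocontrol is needed. Sensitive groups are the terminal alkene (migration into conjugation, hydrogenation), the electron-rich phenol (oxidation) and the acid-labile C2–O1 bond. The difficulty is that neither stereocentre carries a functional handle (only H, CH3 and aryl), so auxiliary- or carbonyl-based methods would cost extra redox steps.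

## Retrosynthetic reasoning

**16 to 14 (C5–allyl bond).** The C5–CH2 bond is cut by a retro-Claisen rearrangement, which leads to the C6 allyl ether 14. The allyl group thus serves first as the protecting group of the C6 oxygen and then becomes the C-allyl substituent while the phenol is revealed, so no separate protection, deprotection or cross-coupling is needed. The forward reaction must deliver the allyl group to C5 and not to C7, through the ortho-dienone 15.

**14 to 11 and 12 (O1–C2 and C2–C3 bonds).** Both bonds to C2 are cut at once. This leaves the ortho-quinone methide 11 (all carbons of the benzo ring plus C3 and its methyl group) and the benzylidene unit as the chiral sulfonium ylide 12. The cut is made here because C2 is the only atom of the oxygen ring that does not belong to the resorcinol-derived fragment, and because a [4+1] annulation forms the ring and both stereocentres in one operation from two fragments without stereocentres in their carbon skeletons. The forward reaction passes through betaine 13 and must control the face of the ylide (C2) and the relative topicity of the addition (C3).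

**11 to 5, 4, 3, 1 and 2.** The quinone methide 11 is too reactive to store. It is released in the flask from the racemic sulfone 5 by base-induced loss of a sulfinate leaving group, which erases the stereocentre of 5. Sulfone 5 comes from the benzylic alcohol 4, this from ketone 3 by hydride reduction, and 3 from the commercial dihydroxyacetophenone 1 and allyl bromide 2 by selective O-alkylation.

**12 to 10, 8 and 9; 8 to 7 and 6.** The ylide 12 is the conjugate base of the sulfonium salt 10, made by S-alkylation of the C2-symmetric thiolane 8 with the benzylic bromide 9. Thiolane 8 is reached by double inversion from the dimesylate 7 of the commercial diol 6. A C2-symmetric sulfide is chosen because it can give only one sulfonium species, and it is set free again in the key step.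

## Alternatives that were turned down

**Alternative 1:** (the textbook, biomimetic route) Disconnection of C3–C3a and O1–C2. Forward key step: two-electron oxidation of 3-methoxy-4-(prop-2-en-1-yl)phenol A1 with a hypervalent iodine oxidant. The phenoxonium ion is attacked at its allyl-bearing para carbon by the propenyl arene A2, and the benzylic cation is closed by the methoxy oxygen with loss of methyl. This gives the 3a-allyl dienone A3, whose Cope rearrangement (allyl from C3a to C5) and tautomerisation give 16. It is the shortest route on paper. It was turned down because the cationic cycloaddition offers no handle for absolute stereocontrol, so A3 would be racemic and a resolution would be needed. In addition, the phenoxonium ion can be captured by solvent or add in a [5+2] mode, which lowers the expected efficiency.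

**Alternative 2:** Disconnection of C2–C3 by carbene C–H insertion. Forward key step: the aryldiazoacetate A4 is decomposed by a chiral dirhodium tetracarboxylate (divalent rhodium), and the carbene inserts into the benzylic C–H bond of the trimethoxybenzyl ether to give the cis ester A5. It was turned down because C3 is born as an ester. A5 must be epimerised at C3 to trans and the ester reduced to methyl in three further steps (reduction, activation, reduction). The diazo precursor itself needs about four steps, and the allyl ether is a competing site for the carbene. The key step would build the ring but leave most of the work to functional group adjustment.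

**Alternative 3:** Dearomatisation of a benzofuran. Forward key step: asymmetric hydrogenation of the C2=C3 bond of the 2-aryl-3-methylbenzofuran A6 with a chiral ruthenium carbene catalyst gives the cis dihydrobenzofuran A7, which is then epimerised at C2 with acid to the trans isomer. It was turned down for three reasons. The furan double bond is tetrasubstituted and carries an aryl and an alkyl group, a pattern for which high enantioselectivity cannot be counted on. The allyl group cannot be present during hydrogenation, so a protecting group exchange is added. The cis product must be corrected through a benzylic cation. The route is longer and its stereochemical step is no safer than the one chosen.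

Key step: step 7

Remark: the SMILES is read as (2S,3S), trans. The enantiomer of the thiolane is chosen from the facial model given in step 7; should the sense of induction prove opposite, the mirror-image thiolane would be used in the same way.

## Route

Step 1
Reactants: 1 1-(2,4-dihydroxyphenyl)ethan-1-one; 2 allyl bromide
Product: 3 1-[2-hydroxy-4-(prop-2-en-1-yloxy)phenyl]ethan-1-one
Conditions: K2CO3 (1.1 equiv), acetone, reflux
Reagents that add atoms: none
Why: Williamson ether synthesis; the C2 hydroxyl is hydrogen-bonded to the acetyl carbonyl and much less nucleophilic, so alkylation should occur at the C4 hydroxyl only.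

Step 2
Reactants: 3 1-[2-hydroxy-4-(prop-2-en-1-yloxy)phenyl]ethan-1-one
Product: 4 rac-2-(1-hydroxyethyl)-5-(prop-2-en-1-yloxy)phenol
Conditions: NaBH4, MeOH/THF, 0 °C to rt; neutral work-up, used without storage
Reagents that add atoms: none
Why: Borohydride reduction of the aryl ketone; the new stereocentre need not be controlled because it is erased in step 7, and the allyl ether is inert.

Step 3
Reactants: 4 rac-2-(1-hydroxyethyl)-5-(prop-2-en-1-yloxy)phenol
Product: 5 rac-2-[1-(4-methylbenzenesulfonyl)ethyl]-5-(prop-2-en-1-yloxy)phenol
Conditions: p-TolSO2H (1.3 equiv), CH2Cl2, 0 °C to rt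
Reagents that add atoms: p-toluenesulfinic acid, Cc1ccc(cc1)S(=O)O
Why: The ortho-hydroxy, para-alkoxy benzylic alcohol ionises under the mild acidity of the sulfinic acid and the cation is captured at sulfur (S-alkylation of a sulfinate), the standard entry to 2-(1-sulfonylalkyl)phenols; the sulfone stores the quinone methide in a form that base releases.

Step 4
Reactants: 6 (2R,5R)-hexane-2,5-diol
Product: 7 (2R,5R)-hexane-2,5-diyl dimethanesulfonate
Conditions: MsCl (2.2 equiv), Et3N, CH2Cl2, −10 to 0 °C
Reagents that add atoms: methanesulfonyl chloride, CS(=O)(=O)Cl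
Why: Sulfonylation of both secondary alcohols at oxygen; no bond to a stereocentre is broken, so the configuration is retained.

Step 5
Reactants: 7 (2R,5R)-hexane-2,5-diyl dimethanesulfonate
Product: 8 (2S,5S)-2,5-dimethylthiolane
Conditions: Na2S·9H2O, EtOH, rt; isolation by distillation
Reagents that add atoms: sodium sulfide, [Na+].[Na+].[S-2]
Why: Two consecutive SN2 displacements by sulfide (intermolecular, then 5-exo-tet), each with inversion, should turn the (R,R)-dimesylate into the trans (S,S)-thiolane.

Step 6
Reactants: 8 (2S,5S)-2,5-dimethylthiolane; 9 5-(bromomethyl)-1,2,3-trimethoxybenzene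
Product: 10 (2S,5S)-2,5-dimethyl-1-(3,4,5-trimethoxybenzyl)thiolan-1-ium tetrafluoroborate
Conditions: NaBF4 (aq.), CH2Cl2, rt
Reagents that add atoms: sodium tetrafluoroborate, [Na+].F[B-](F)(F)F
Why: S-alkylation of the sulfide by the benzylic bromide; exchange to the non-nucleophilic tetrafluoroborate prevents dealkylation by bromide, and the C2 symmetry of 8 means that only one sulfonium salt can form.

Step 7
Reactants: 5 rac-2-[1-(4-methylbenzenesulfonyl)ethyl]-5-(prop-2-en-1-yloxy)phenol; 10 (2S,5S)-2,5-dimethyl-1-(3,4,5-trimethoxybenzyl)thiolan-1-ium tetrafluoroborate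
Product: 14 (2S,3S)-3-methyl-6-(prop-2-en-1-yloxy)-2-(3,4,5-trimethoxyphenyl)-2,3-dihydro-1-benzofuran, via ortho-quinone methide 11 (not isolated), via sulfonium ylide 12 (not isolated), via phenoxide-sulfonium betaine 13 (not isolated)
Conditions: Cs2CO3 (3 equiv), MeCN, 0 °C to rt; 5 added slowly to 10 (1.3 equiv) and the base
Reagents that add atoms: none
Why: Proposed new method: the carbonate deprotonates the phenol of 5, which expels toluenesulfinate to give the planar ortho-quinone methide 11 (both enantiomers of 5 converge), and it converts 10 into the aryl-substituted ylide 12; the ylide carbon adds to the exocyclic methide carbon of 11 (conjugate addition driven by rearomatisation) to give betaine 13, whose phenoxide displaces the thiolane at C2 with inversion. The closest known reaction types are the base-mediated [4+1] annulation of ortho-quinone methides released from 2-(1-sulfonylalkyl)phenols with carbonyl-stabilised sulfonium ylides, which gives trans-2,3-dihydrobenzofurans, and the asymmetric benzylidene transfer from 2,5-dimethylthiolanium benzylides to aldehydes; new is the use of a chiral aryl-substituted ylide as the one-carbon partner of an ortho-quinone methide. The ring O1–C2–C3–C3a–C7a closes by a 5-exo-tet displacement (O1–C2 bond) after the intermolecular C2–C3 bond formation. C2 is controlled by the thiolane: its C2 symmetry allows only one sulfonium species, the ylide holds its aryl group syn to the sulfur lone pair, and the ring methyl group cis to the ylide carbon shields one face, which for the (2S,5S)-thiolane predicts the R sulfonium carbon in 13 and, after inversion, 2S. C3 is set in the same C–C bond formation by the relative topicity of the addition to (E)-11: the staggered approach that keeps the trimethoxyphenyl group anti to the methyl group gives the betaine that closes to the trans ring, the outcome generally found in such annulations. The step needs capture of 11 by 12 to outrun tautomerisation of 11 to a 2-vinylphenol and its dimerisation; the C6 allyloxy group (a vinylogous ester) tempers 11, reversible re-addition of sulfinate and slow addition of 5 keep its concentration low, and 12 is the strongest nucleophile present. Thiolane 8 is released and can be recovered, and crystallisation of 14 should raise the enantiomeric purity if needed.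

Step 8
Reactants: 14 (2S,3S)-3-methyl-6-(prop-2-en-1-yloxy)-2-(3,4,5-trimethoxyphenyl)-2,3-dihydro-1-benzofuran
Product: 16 (2S,3S)-3-methyl-5-(prop-2-en-1-yl)-2-(3,4,5-trimethoxyphenyl)-2,3-dihydro-1-benzofuran-6-ol, via ortho-dienone 15 (not isolated)
Conditions: PhNEt2, 190 °C, sealed tube under argon
Reagents that add atoms: none
Why: Aromatic Claisen rearrangement ([3,3]-sigmatropic shift to dienone 15, then tautomerisation to the phenol). Migration to C5 rather than C7 is expected because the fused five-membered ring gives the C5–C6 bond more double-bond character than C6–C7, because C7 is flanked by two oxygens, and because migration away from a meta oxygen donor is the usual course. The basic, aprotic medium leaves the C2–O1 bond and both stereocentres untouched.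

## Compound list

1 | 1-(2,4-dihydroxyphenyl)ethan-1-one | CC(=O)c1ccc(O)cc1O | starting material
2 | allyl bromide (3-bromoprop-1-ene) | C=CCBr | starting material
3 | 1-[2-hydroxy-4-(prop-2-en-1-yloxy)phenyl]ethan-1-one | CC(=O)c1ccc(OCC=C)cc1O | intermediate
4 | rac-2-(1-hydroxyethyl)-5-(prop-2-en-1-yloxy)phenol | CC(O)c1ccc(OCC=C)cc1O | intermediate
5 | rac-2-[1-(4-methylbenzenesulfonyl)ethyl]-5-(prop-2-en-1-yloxy)phenol | CC(c1ccc(OCC=C)cc1O)S(=O)(=O)c1ccc(C)cc1 | intermediate
6 | (2R,5R)-hexane-2,5-diol | C[C@@H](O)CC[C@@H](C)O | starting material
7 | (2R,5R)-hexane-2,5-diyl dimethanesulfonate | C[C@@H](OS(C)(=O)=O)CC[C@@H](C)OS(C)(=O)=O | intermediate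
8 | (2S,5S)-2,5-dimethylthiolane | C[C@H]1CC[C@H](C)S1 | intermediate
9 | 5-(bromomethyl)-1,2,3-trimethoxybenzene | COc1cc(CBr)cc(OC)c1OC | starting material
10 | (2S,5S)-2,5-dimethyl-1-(3,4,5-trimethoxybenzyl)thiolan-1-ium tetrafluoroborate | COc1cc(C[S+]2[C@@H](C)CC[C@@H]2C)cc(OC)c1OC.F[B-](F)(F)F | intermediate
11 | (6E)-6-ethylidene-3-(prop-2-en-1-yloxy)cyclohexa-2,4-dien-1-one | C/C=C1/C(=O)C=C(OCC=C)C=C1 | intermediate (not isolated)
12 | [(2S,5S)-2,5-dimethylthiolan-1-ium-1-yl](3,4,5-trimethoxyphenyl)methanide | COc1cc([CH-][S+]2[C@@H](C)CC[C@@H]2C)cc(OC)c1OC | intermediate (not isolated)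
13 | 2-{(1R,2S)-1-[(2S,5S)-2,5-dimethylthiolan-1-ium-1-yl]-1-(3,4,5-trimethoxyphenyl)propan-2-yl}-5-(prop-2-en-1-yloxy)phenolate | C[C@@H](c1ccc(OCC=C)cc1[O-])[C@H](c1cc(OC)c(OC)c(OC)c1)[S+]1[C@@H](C)CC[C@@H]1C | intermediate (not isolated)
14 | (2S,3S)-3-methyl-6-(prop-2-en-1-yloxy)-2-(3,4,5-trimethoxyphenyl)-2,3-dihydro-1-benzofuran | C=CCOc1ccc2c(c1)O[C@H](c1cc(OC)c(OC)c(OC)c1)[C@H]2C | intermediate
15 | (2S,3S)-3-methyl-5-(prop-2-en-1-yl)-2-(3,4,5-trimethoxyphenyl)-3,5-dihydro-1-benzofuran-6(2H)-one (mixture at C5) | C=CCC1C=C2C(=CC1=O)O[C@H](c1cc(OC)c(OC)c(OC)c1)[C@H]2C | intermediate (not isolated)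
16 | (2S,3S)-3-methyl-5-(prop-2-en-1-yl)-2-(3,4,5-trimethoxyphenyl)-2,3-dihydro-1-benzofuran-6-ol | C=CCc1cc2c(cc1O)O[C@H](c1cc(OC)c(OC)c(OC)c1)[C@H]2C | target

## Step count and risk

Total: 8 steps. Longest linear sequence: 5 steps (steps 1, 2, 3, 7, 8; the thiolane branch, steps 4, 5, 6, 7, 8, is equally long).

**Step 7 (key step, proposed new method).** Three processes are most likely to go wrong:
- Tautomerisation of the ethylidene quinone methide to a vinylphenol, followed by oligomerisation, may outrun capture by the ylide, because carbonate generates the ylide slowly.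
- Discrimination between the two faces of the quinone methide may be insufficient. This would be serious because the minor diastereomer would differ at C3, and an acid equilibration at C2 would then lead into the enantiomeric series.
- The released sulfinate may dealkylate the benzylic sulfonium salt.

Fallback with known chemistry, setting out from allyl bromide 2 and returning to the route at 14: 3-bromo-4-iodophenol F1 would be O-allylated with 2 (K2CO3, acetone) to 2-bromo-1-iodo-4-(prop-2-en-1-yloxy)benzene F2. Palladium-catalysed α-arylation of 1-(3,4,5-trimethoxyphenyl)propan-1-one F3 with F2 at its C–I bond (Pd2(dba)3 as zerovalent palladium source, Xantphos, NaOt-Bu, THF, 60 °C) should give rac-2-[2-bromo-4-(prop-2-en-1-yloxy)phenyl]-1-(3,4,5-trimethoxyphenyl)propan-1-one F4. Its α-centre is configurationally labile, so asymmetric transfer hydrogenation under dynamic kinetic resolution (RuCl[(S,S)-TsDPEN](p-cymene), HCO2H/Et3N) should funnel both enantiomers into (1S,2S)-2-[2-bromo-4-(prop-2-en-1-yloxy)phenyl]-1-(3,4,5-trimethoxyphenyl)propan-1-ol F5. Copper-catalysed intramolecular O-arylation (CuI, 1,10-phenanthroline, Cs2CO3, toluene, 110 °C) would then close the O1–C7a bond with retention at both centres and give 14. This fallback separates ring closure from stereocontrol and needs four steps in place of one.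

**Step 8 (Claisen rearrangement).** Partial migration of the allyl group to C7, the other position ortho to the C6 oxygen, is the main risk; thermal erosion at the benzylic C2–O1 bond is a lesser one. Fallback, setting out from 14 and returning at 16: the allyl ether would be cleaved (Pd(PPh3)4, morpholine, THF, rt) to (2S,3S)-3-methyl-2-(3,4,5-trimethoxyphenyl)-2,3-dihydro-1-benzofuran-6-ol F6. Bromination (N-bromosuccinimide, MeCN, −20 °C) at C5, which is ortho to the hydroxyl, para to O1 and the less hindered site, should give (2S,3S)-5-bromo-3-methyl-2-(3,4,5-trimethoxyphenyl)-2,3-dihydro-1-benzofuran-6-ol F7. A Stille coupling with allyltributylstannane (Pd(PPh3)4, DMF, 90 °C) would then install the allyl group at the position fixed by the halogen and give 16.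

**Step 3 (sulfone formation).** Acid-promoted self-condensation is the risk: the benzylic cation may alkylate the electron-rich resorcinol ring of a second molecule before the sulfinate captures it. Fallback without acid, setting out from 4 and returning at 11 within step 7: the phenol of 4 would be silylated selectively (TBSCl, imidazole, DMF, 0 °C) to rac-1-[2-(tert-butyldimethylsilyloxy)-4-(prop-2-en-1-yloxy)phenyl]ethan-1-ol F8. The benzylic alcohol would be acetylated (Ac2O, pyridine, DMAP) to rac-1-[2-(tert-butyldimethylsilyloxy)-4-(prop-2-en-1-yloxy)phenyl]ethyl acetate F9. In step 7, F9 would replace 5, and fluoride (CsF, MeCN) would unmask the phenoxide, which expels acetate and gives 11 in the presence of ylide 12.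

## Further compounds

F1 | step 7 | 3-bromo-4-iodophenol | Oc1ccc(I)c(Br)c1
F2 | step 7 | 2-bromo-1-iodo-4-(prop-2-en-1-yloxy)benzene | C=CCOc1ccc(I)c(Br)c1
F3 | step 7 | 1-(3,4,5-trimethoxyphenyl)propan-1-one | CCC(=O)c1cc(OC)c(OC)c(OC)c1
F4 | step 7 | rac-2-[2-bromo-4-(prop-2-en-1-yloxy)phenyl]-1-(3,4,5-trimethoxyphenyl)propan-1-one | CC(C(=O)c1cc(OC)c(OC)c(OC)c1)c1ccc(OCC=C)cc1Br
F5 | step 7 | (1S,2S)-2-[2-bromo-4-(prop-2-en-1-yloxy)phenyl]-1-(3,4,5-trimethoxyphenyl)propan-1-ol | C[C@@H](c1ccc(OCC=C)cc1Br)[C@H](O)c1cc(OC)c(OC)c(OC)c1
F6 | step 8 | (2S,3S)-3-methyl-2-(3,4,5-trimethoxyphenyl)-2,3-dihydro-1-benzofuran-6-ol | Oc1ccc2c(c1)O[C@H](c1cc(OC)c(OC)c(OC)c1)[C@H]2C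
F7 | step 8 | (2S,3S)-5-bromo-3-methyl-2-(3,4,5-trimethoxyphenyl)-2,3-dihydro-1-benzofuran-6-ol | Brc1cc2c(cc1O)O[C@H](c1cc(OC)c(OC)c(OC)c1)[C@H]2C
F8 | step 3 | rac-1-[2-(tert-butyldimethylsilyloxy)-4-(prop-2-en-1-yloxy)phenyl]ethan-1-ol | CC(O)c1ccc(OCC=C)cc1O[Si](C)(C)C(C)(C)C
F9 | step 3 | rac-1-[2-(tert-butyldimethylsilyloxy)-4-(prop-2-en-1-yloxy)phenyl]ethyl acetate | CC(OC(C)=O)c1ccc(OCC=C)cc1O[Si](C)(C)C(C)(C)C
A1 | alternative 1 | 3-methoxy-4-(prop-2-en-1-yl)phenol | C=CCc1ccc(O)cc1OC
A2 | alternative 1 | 1,2,3-trimethoxy-5-[(1E)-prop-1-en-1-yl]benzene | C/C=C/c1cc(OC)c(OC)c(OC)c1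
A3 | alternative 1 | rac-3-methyl-3a-(prop-2-en-1-yl)-2-(3,4,5-trimethoxyphenyl)-3,3a-dihydro-1-benzofuran-6(2H)-one | C=CCC12C=CC(=O)C=C1OC(c1cc(OC)c(OC)c(OC)c1)C2C
A4 | alternative 2 | methyl 2-diazo-2-{4-(prop-2-en-1-yloxy)-2-[(3,4,5-trimethoxybenzyl)oxy]phenyl}acetate | COC(=O)C(=[N+]=[N-])c1ccc(OCC=C)cc1OCc1cc(OC)c(OC)c(OC)c1
A5 | alternative 2 | methyl (2S,3R)-6-(prop-2-en-1-yloxy)-2-(3,4,5-trimethoxyphenyl)-2,3-dihydro-1-benzofuran-3-carboxylate | C=CCOc1ccc2c(c1)O[C@H](c1cc(OC)c(OC)c(OC)c1)[C@@H]2C(=O)OC
A6 | alternative 3 | tert-butyldimethyl{[3-methyl-2-(3,4,5-trimethoxyphenyl)-1-benzofuran-6-yl]oxy}silane | Cc1c(-c2cc(OC)c(OC)c(OC)c2)oc2cc(O[Si](C)(C)C(C)(C)C)ccc12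
A7 | alternative 3 | tert-butyldimethyl{[(2R,3S)-3-methyl-2-(3,4,5-trimethoxyphenyl)-2,3-dihydro-1-benzofuran-6-yl]oxy}silane | CC(C)(C)[Si](C)(C)Oc1ccc2c(c1)O[C@@H](c1cc(OC)c(OC)c(OC)c1)[C@H]2C
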